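Atom numbers are those of the target: ring A is C10–C1–C2–C3–C4–C5–C6, ring B is C6–C7–C8–C9–C10, and the side chain C11–C15 sits on C7 (methyls on C3, C10, C11 and two on C15). Compound numbers 1–26 are those of the steps and of the list after them; TBS = tert-butyldimethylsilyl.

## Analysis of the target

The target is a trans-fused bicyclo[5.3.0]decane in which the seven-membered ring A and the five-membered ring B share the bond C6–C10. It has six stereocentres, (1S,2S,3R,6S,7R,10S) in this numbering. The C10 methyl and H6 lie on opposite faces, the side chain on C7 lies on the face of H6, and the acetate on C1 is also on that face, trans to the C10 methyl. The epoxide oxygen across C2–C3 is on the same face as the acetate. The side chain is an (E,E)-diene, C11(CH3)=C12–C13=C14, that ends in the tertiary carbinol C15. That carbinol is doubly allylic and ionizes with acid, the epoxy acetate is also acid-sensitive and the acetate is base-labile, so the last steps must be neutral or mildly basic. The hard points are the quaternary C10 at the ring fusion next to the oxygenated C1, the trans 5–7 fusion, an oxygen at C1 on the face that a hydride reagent would not choose unaided, and the trisubstituted (E)-alkene C11=C12. The strategy rests on one feature: C1 lies between C2 and the fully substituted C10, so C10–C1–C2 is a latent 2-oxyallyl cation, and C3–C4–C5–C6 is a latent 1,3-diene whose terminus C3 already bears its methyl. The chain C7–C8–C9 joins the two, so a single (4+3) event can close both rings.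

## Retrosynthetic reasoning

**End game at C1, C2, C3 and C15 (26 back to 22).** The acetyl C–O bond is cut last, because the methyl nucleophile that builds C15 would cleave an acetate. The two C15–CH3 bonds of 25 are cut back to the ester of 24. The epoxide C–O bonds of 24 are cut back to the allylic alcohol 23, and this must precede the creation of the C15 carbinol, which would otherwise direct oxidation to C13=C14. The C1–H bond of 23 is cut back to the enone 22; the forward reduction has to deliver hydrogen to the face of the C10 methyl, so it needs reagent control.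

**Side chain (22 back to 18).** The C11=C12 bond is cut to the methyl ketone 20 and the four-carbon phosphonate 21, which brings C12–C15 in one olefination. The acetyl group of 20 is unmasked only at this point, from the silyl-protected carbinol of 18 through 19. Before this point C7–H is allylic to the diene, and a carbonyl at C11 would make it epimerizable and let the diene slip into conjugation. A ketal at C11 was considered for the same role, but it would have to be installed on exactly such a ketone, and its oxygens could also capture the cation of the key step.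

**Ring A adjustment (18 back to 16).** The C2=C3 enone of 18 is traced to the saturated ketone 17 and then to the cycloadduct 16, whose C4=C5 alkene is the residue of the diene. The dehydrogenation is unambiguous because C10 is quaternary, which leaves C2 as the only enolizable position.

**Key disconnection (16 back to 14).** The bonds C2–C3 and C6–C10 are cut together, opening both rings to the acyclic chloro ketone 14 through the oxyallyl cation 15. No other pair of cuts removes both rings, the quaternary centre and the ring-fusion stereochemistry at once while leaving a precursor whose only preset stereocentre is C7. The forward step must give the trans fusion and the correct sense relative to C7.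

**Chloride and C9=C10 (14 back to 10).** The C10–Cl bond is cut to the silyl enol ether 13. Direct chlorination of a methyl ketone would be ambiguous between C2 and C10 and is hard to reconcile with the diene, whereas conjugate hydride addition to the enone 12 fixes the enol double bond between C1 and C10. The configuration at C10 is deliberately left uncontrolled, since both epimers give the same cation. The C9=C10 bond of 12 is cut to the aldehyde 10 and the ylide 11.

**Diene and C6 (10 back to 3).** The aldehyde 10 comes from the alcohol 9. The C4–C5 single bond of the diene is cut to the (E)-vinyl iodide 7 and the (E)-boronic acid 8, because an sp2–sp2 coupling fixes both geometries. Carbon C5 is traced through the alkyne 5 to the lactol 4 and the lactone 3. The lactone ring supplies C6 as its carbonyl carbon and C9 as its oxygen-bearing carbon, and the two ends are told apart without a protecting group.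

**C7 (3 back to 1).** The only stereocentre of the precursor that survives is set by asymmetric hydrogenation of the racemic keto lactone 1, whose C7 epimerizes freely, to give 2. A chiral-auxiliary enolate alkylation joining C7 to C8 was considered and put aside. It would need an imide enolate to react with an unactivated primary alkyl halide, and it would place C7 between a carbonyl group and the diene.

## Alternatives that were turned down

**Alternative 1:** The C1–C10 bond is disconnected by a retro-[3,3] shift to the cis-divinylcyclopropane A2, built from the cyclopentene obtained by ring contraction of (R)-limonene A3. In the forward step, heating A2 breaks the cyclopropane bond C3–C5 and joins the (E)-alkenylboronate carbon C1 to the cyclopentene carbon C10. This gives the cyclohepta-1,4-diene A1 with boron on C1.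
- For: C7 comes from the chiral pool. C1 and C10 are created together and stereospecifically, and oxidation of the boronate gives the C1 alcohol next to the C2=C3 alkene, ready for directed epoxidation. On the C1 configuration and on the oxidation pattern of ring A this route is stronger than the chosen one, which must overcome substrate bias in a ketone reduction (step 17).
- Against: the C10 methyl is the inward-pointing substituent of the boat transition state, so the rearrangement should be slow and compete with epimerization of the cyclopropane. The absolute configuration of the cyclopropane must be set relative to C7, because it decides which face of C10 is bonded. C6 remains sp2 in A1, so the ring-fusion hydrogen has to be added later to C5=C6 from the correct face and in the presence of two other alkenes. The isopropenyl group then needs selective cleavage before the side chain can be attached.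
- Comparison: the chosen strategy sets C6 and C10 in the ring-forming step itself and never has to differentiate alkenes.

**Alternative 2:** The C7–C8 bond is disconnected by a retro-Wolff step, ring B being seen as a contracted six-membered ring in the trans-fused diazo ketone A5. In the forward step, light expels nitrogen, C8 migrates from the carbonyl carbon C11 to C7, and the ketene is trapped as the methyl ester A4.
- For: the trans fusion and C10 are secured at a six–seven stage where they are easy to control, the ring contraction of cyclic 2-diazo ketones is dependable, and C11 arrives as a carboxyl carbon. In predictability of the ring fusion this route is stronger than a cycloaddition.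
- Against: the key step makes one bond and fixes no stereocentre with certainty, since C7 is set by protonation of the ketene. Ring A of A4 carries neither the C3 methyl nor the C2=C3 unsaturation, which cost a dehydrogenation, a conjugate methyl addition and a second dehydrogenation. A5 itself requires a long linear build of a bicyclic ketone with the quaternary C10.
- Comparison: the chosen strategy offers convergence in its place: two rings, two bonds and three stereocentres from an acyclic chain, with the C3 methyl already present.

**Alternative 3:** The bonds C6–C7 and C9–C10 are disconnected from a preformed ring A, the cross-conjugated dienone A7. In the forward step a copper–carbene catalyst adds the α-alkenylalane A8 to C6, and the aluminium enolate is allylated at C10 anti to the new substituent to give A6. Ring B would follow by ring-closing metathesis.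
- For: the step is catalytic and enantioselective, both ring-fusion centres arise in one flask, and ring A arrives with the C1 ketone and the C2=C3 enone in place. On step count and on the oxidation state of ring A this route is stronger than the chosen one.
- Against: the acceptor is an α-methyl enone inside a seven-membered dienone, a class that is sluggish and little explored in enantioselective conjugate addition. The aluminium-bearing carbon of A8 is flanked by a fully substituted ketal carbon, so both its preparation and its transfer are doubtful. C7 is not set: after metathesis the C7=C8 alkene must be reduced beside the enone and from the face of the C10 methyl, or the centre corrected later.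
- Comparison: the chosen key step is intramolecular, its regiochemistry is fixed by the tether and by the quaternary C10, and C7 is secured beforehand by a dependable hydrogenation.

Key step: step 11

Assumption: the (R)-BINAP complex is taken to give the syn (3S,1'R) hydroxy lactone 2, the usual sense of such hydrogenations. Only the ring carbon matters, because the carbinol carbon is oxidized in step 15, so the antipodal ligand would serve if it is the one that delivers (3S).

## Route

**Step 1**
Reactants: 1 3-acetyldihydrofuran-2(3H)-one (racemic α-acetyl-γ-butyrolactone)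
Product: 2 (3S)-3-[(1R)-1-hydroxyethyl]dihydrofuran-2(3H)-one
Conditions: H2 (100 atm), RuBr2[(R)-BINAP] (cat.), CH2Cl2/MeOH, 50 °C
Reagents that add atoms: none
Why: Asymmetric hydrogenation of a β-keto lactone with dynamic kinetic resolution: the doubly activated C7–H epimerizes through the enol faster than the divalent ruthenium hydride reduces the ketone, so one enantiomer is drained. The ligand fixes C7 as the target requires and C11 as a temporary carbinol centre that disappears in step 15.

**Step 2**
Reactants: 2 (3S)-3-[(1R)-1-hydroxyethyl]dihydrofuran-2(3H)-one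
Product: 3 (3S)-3-[(1R)-1-(tert-butyldimethylsilyloxy)ethyl]dihydrofuran-2(3H)-one
Conditions: TBSCl, imidazole, DMF, rt
Reagents that add atoms: tert-butyldimethylsilyl chloride, CC(C)(C)[Si](C)(C)Cl
Why: Silylation of a secondary alcohol under imidazole catalysis; the base is too weak to epimerize the lactone α-carbon or to trigger retro-aldol cleavage.

**Step 3**
Reactants: 3 (3S)-3-[(1R)-1-(tert-butyldimethylsilyloxy)ethyl]dihydrofuran-2(3H)-one
Product: 4 (3S)-3-[(1R)-1-(tert-butyldimethylsilyloxy)ethyl]tetrahydrofuran-2-ol (both anomers)
Conditions: i-Bu2AlH (1.1 equiv), CH2Cl2, −78 °C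
Reagents that add atoms: none
Why: Half-reduction of a γ-lactone: the tetrahedral aluminate is stable at low temperature and gives the lactol on work-up, so C6 reaches the aldehyde level while C9 stays masked in the ring.

**Step 4**
Reactants: 4 (3S)-3-[(1R)-1-(tert-butyldimethylsilyloxy)ethyl]tetrahydrofuran-2-ol
Product: 5 (3R)-3-[(1R)-1-(tert-butyldimethylsilyloxy)ethyl]pent-4-yn-1-ol
Conditions: dimethyl (1-diazo-2-oxopropyl)phosphonate, K2CO3, MeOH, 0 °C → rt
Reagents that add atoms: dimethyl (1-diazo-2-oxopropyl)phosphonate, CC(=O)C(=[N+]=[N-])P(=O)(OC)OC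
Why: Seyferth–Gilbert homologation in its Ohira–Bestmann form acts on the open hydroxy aldehyde tautomer of the lactol, turning C6 into a terminal alkyne (C5 from the reagent) and freeing C9 as a primary alcohol. Carbonate in methanol is mild enough for α-branched β-silyloxy aldehydes.

**Step 5**
Reactants: 5 (3R)-3-[(1R)-1-(tert-butyldimethylsilyloxy)ethyl]pent-4-yn-1-ol
Product: 7 (3R,4E)-3-[(1R)-1-(tert-butyldimethylsilyloxy)ethyl]-5-iodopent-4-en-1-ol, via alkenylzirconocene chloride 6 (not isolated)
Conditions: Cp2Zr(H)Cl (2.5 equiv), THF, rt; then I2, 0 °C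
Reagents that add atoms: iodine, II; Cp2Zr(H)Cl, [H][Zr](Cl)(C1C=CC=C1)C1C=CC=C1 (its zirconium stays only in intermediate 6)
Why: Hydrozirconation adds Zr–H syn with zirconium on the terminal carbon, and iodinolysis goes with retention, so C5=C6 is (E). The hydroxyl only consumes a further equivalent of the hydride as its alkoxide, which is released on work-up.

**Step 6**
Reactants: 7 (3R,4E)-3-[(1R)-1-(tert-butyldimethylsilyloxy)ethyl]-5-iodopent-4-en-1-ol; 8 (E)-prop-1-en-1-ylboronic acid
Product: 9 (3R,4E,6E)-3-[(1R)-1-(tert-butyldimethylsilyloxy)ethyl]octa-4,6-dien-1-ol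
Conditions: Pd(PPh3)4 (5 mol%), aq. KOH, THF, 50 °C
Reagents that add atoms: none
Why: Suzuki–Miyaura coupling with zerovalent palladium proceeds with retention at both sp2 carbons and so gives the (E,E)-diene C3–C6 with the C3 methyl in place.

**Step 7**
Reactants: 9 (3R,4E,6E)-3-[(1R)-1-(tert-butyldimethylsilyloxy)ethyl]octa-4,6-dien-1-ol
Product: 10 (3R,4E,6E)-3-[(1R)-1-(tert-butyldimethylsilyloxy)ethyl]octa-4,6-dienal
Conditions: Dess–Martin periodinane, CH2Cl2, 0 °C → rt
Reagents that add atoms: none
Why: Dess–Martin oxidation of a primary alcohol under near-neutral conditions; C7 is β to the new aldehyde and cannot epimerize, and the diene and silyl ether are untouched.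

**Step 8**
Reactants: 10 (3R,4E,6E)-3-[(1R)-1-(tert-butyldimethylsilyloxy)ethyl]octa-4,6-dienal; 11 3-(triphenylphosphoranylidene)butan-2-one
Product: 12 (3E,6R,7E,9E)-6-[(1R)-1-(tert-butyldimethylsilyloxy)ethyl]-3-methylundeca-3,7,9-trien-2-one
Conditions: toluene, 90 °C
Reagents that add atoms: none
Why: Wittig olefination with a stabilized ylide forms C9=C10 and brings C10 with its methyl, C1 and C2; the (E) geometry expected is of no consequence because the alkene is reduced next.

**Step 9**
Reactants: 12 (3E,6R,7E,9E)-6-[(1R)-1-(tert-butyldimethylsilyloxy)ethyl]-3-methylundeca-3,7,9-trien-2-one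
Product: 13 (6R,7E,9E)-6-[(1R)-1-(tert-butyldimethylsilyloxy)ethyl]-2-[dimethyl(phenyl)silyloxy]-3-methylundeca-2,7,9-triene (enol ether geometry not controlled)
Conditions: [(Ph3P)CuH]6 (3 mol%), PhMe2SiH, toluene, rt
Reagents that add atoms: dimethylphenylsilane, C[SiH](C)c1ccccc1
Why: Copper hydride-catalysed 1,4-hydrosilylation delivers hydride to C9 and traps the enolate on oxygen, so the enol double bond lies specifically between C1 and C10. Unactivated dienes and silyl ethers do not react with this catalyst.

**Step 10**
Reactants: 13 (6R,7E,9E)-6-[(1R)-1-(tert-butyldimethylsilyloxy)ethyl]-2-[dimethyl(phenyl)silyloxy]-3-methylundeca-2,7,9-triene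
Product: 14 (6R,7E,9E)-6-[(1R)-1-(tert-butyldimethylsilyloxy)ethyl]-3-chloro-3-methylundeca-7,9-dien-2-one (both C3 epimers)
Conditions: NCS, THF, 0 °C → rt
Reagents that add atoms: N-chlorosuccinimide, O=C1CCC(=O)N1Cl
Why: Electrophilic chlorination of a silyl enol ether puts chlorine on C10 only, giving the tertiary α-chloro ketone regiospecifically. Both C10 epimers are expected and both are used, since they ionize to the same cation.

**Step 11**
Reactants: 14 (6R,7E,9E)-6-[(1R)-1-(tert-butyldimethylsilyloxy)ethyl]-3-chloro-3-methylundeca-7,9-dien-2-one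
Product: 16 (3R,6S,7R,10S)-7-[(1R)-1-(tert-butyldimethylsilyloxy)ethyl]-3,10-dimethylbicyclo[5.3.0]dec-4-en-1-one (target numbering; trans-fused), via oxyallyl cation 15 (not isolated)
Conditions: Et3N (3 equiv), CF3CH2OH (0.02 M), rt
Reagents that add atoms: none
Why: Et3N enolizes 14 toward C2, the only enolizable position because C10 is fully substituted, and the enol(ate) loses chloride in the ionizing solvent to give the single oxyallyl cation 15 from either C10 epimer. The diene then adds across the allyl termini, C6 to C10 and C3 to C2, either concertedly or by enolate capture of an intermediate allylic cation; the closest known reaction type is the base-mediated intramolecular (4+3) cycloaddition of α-halo ketones with tethered 1,3-dienes in fluorinated alcohols. Ring B closes in a 5-exo-trig sense through the C7–C8–C9 tether, and ring A is the seven-membered ring of the cycloaddition, completed by the C2–C3 bond (7-endo if the process is stepwise). C10 and C6 are set together, and the extended transition state should give the trans fusion. Their sense relative to C7 follows from the silyloxyethyl group taking a pseudo-equatorial place on the forming ring B, which puts H6 and H7 trans. C3 follows from suprafacial addition to the (E,E)-diene and is erased in step 13. The step needs trans over cis fusion and needs cation–diene bonding to outrun solvent capture and loss of HCl; the short tether, the electron-rich 1,4-dialkyl diene and the hindered, poorly nucleophilic silyl ether oxygen are what favour this.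

**Step 12**
Reactants: 16 (3R,6S,7R,10S)-7-[(1R)-1-(tert-butyldimethylsilyloxy)ethyl]-3,10-dimethylbicyclo[5.3.0]dec-4-en-1-one
Product: 17 (3S,6S,7R,10S)-7-[(1R)-1-(tert-butyldimethylsilyloxy)ethyl]-3,10-dimethylbicyclo[5.3.0]decan-1-one
Conditions: H2 (1 atm), Pd/C, EtOAc, rt
Reagents that add atoms: none
Why: Heterogeneous hydrogenation of the cis-disubstituted C4=C5 alkene; no stereocentre is made or touched, and the ketone and silyl ether are inert.

**Step 13**
Reactants: 17 (3S,6S,7R,10S)-7-[(1R)-1-(tert-butyldimethylsilyloxy)ethyl]-3,10-dimethylbicyclo[5.3.0]decan-1-one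
Product: 18 (6S,7R,10S)-7-[(1R)-1-(tert-butyldimethylsilyloxy)ethyl]-3,10-dimethylbicyclo[5.3.0]dec-2-en-1-one
Conditions: IBX (2.5 equiv), DMSO/toluene, 70 °C
Reagents that add atoms: none
Why: IBX dehydrogenation of a ketone through its enol; C2 is the only enolizable carbon, so the enone can only be C2=C3. The C3 stereocentre of the cycloadduct is erased here.

**Step 14**
Reactants: 18 (6S,7R,10S)-7-[(1R)-1-(tert-butyldimethylsilyloxy)ethyl]-3,10-dimethylbicyclo[5.3.0]dec-2-en-1-one
Product: 19 (6S,7R,10S)-7-[(1R)-1-hydroxyethyl]-3,10-dimethylbicyclo[5.3.0]dec-2-en-1-one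
Conditions: aq. HF, MeCN, rt
Reagents that add atoms: none
Why: Fluoride-driven cleavage of the secondary silyl ether; the enone is stable to dilute HF.

**Step 15**
Reactants: 19 (6S,7R,10S)-7-[(1R)-1-hydroxyethyl]-3,10-dimethylbicyclo[5.3.0]dec-2-en-1-one
Product: 20 (6S,7R,10S)-7-acetyl-3,10-dimethylbicyclo[5.3.0]dec-2-en-1-one
Conditions: Dess–Martin periodinane, CH2Cl2, rt
Reagents that add atoms: none
Why: Dess–Martin oxidation reveals the C11 methyl ketone and removes the temporary carbinol centre. C7 is now α to a ketone, but its configuration, trans to C5 on ring B and trans to the C10 methyl, is expected to be the more stable one.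

**Step 16**
Reactants: 20 (6S,7R,10S)-7-acetyl-3,10-dimethylbicyclo[5.3.0]dec-2-en-1-one; 21 triethyl 4-phosphonocrotonate
Product: 22 ethyl (2E,4E)-5-[(6S,7R,10S)-3,10-dimethyl-1-oxobicyclo[5.3.0]dec-2-en-7-yl]hexa-2,4-dienoate
Conditions: LiN(SiMe3)2, THF, −78 °C → rt
Reagents that add atoms: none
Why: Vinylogous Horner–Wadsworth–Emmons olefination at the α-carbon of the phosphonate forms C11=C12 and brings C12–C15. The methyl ketone should react in preference to the conjugated C1 carbonyl, which is flanked by the quaternary C10, and the bulk of C7 against the methyl should favour the (E) isomer.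

**Step 17**
Reactants: 22 ethyl (2E,4E)-5-[(6S,7R,10S)-3,10-dimethyl-1-oxobicyclo[5.3.0]dec-2-en-7-yl]hexa-2,4-dienoate
Product: 23 ethyl (2E,4E)-5-[(1R,6S,7R,10S)-1-hydroxy-3,10-dimethylbicyclo[5.3.0]dec-2-en-7-yl]hexa-2,4-dienoate
Conditions: (S)-Me-CBS oxazaborolidine [(S)-1-methyl-3,3-diphenyltetrahydro-1H,3H-pyrrolo[1,2-c][1,3,2]oxazaborole] (0.5 equiv), catecholborane, toluene, −78 °C
Reagents that add atoms: none
Why: Corey–Bakshi–Shibata reduction, in which the catalyst and not the substrate chooses the face. With the quaternary C10 as the larger flank of the carbonyl, the (S)-catalyst should deliver hydride to the face of the C10 methyl and give the (1R) alcohol, with the hydroxyl trans to that methyl. Catecholborane leaves the ester and the alkenes alone at this temperature.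

**Step 18**
Reactants: 23 ethyl (2E,4E)-5-[(1R,6S,7R,10S)-1-hydroxy-3,10-dimethylbicyclo[5.3.0]dec-2-en-7-yl]hexa-2,4-dienoate
Product: 24 ethyl (2E,4E)-5-[(1S,2S,3R,6S,7R,10S)-2,3-epoxy-1-hydroxy-3,10-dimethylbicyclo[5.3.0]dec-7-yl]hexa-2,4-dienoate
Conditions: VO(acac)2 (5 mol%), t-BuOOH, CH2Cl2, 0 °C
Reagents that add atoms: tert-butyl hydroperoxide, CC(C)(C)OO
Why: Hydroxyl-directed epoxidation: the vanadate ester of the C1 alcohol delivers the peroxide oxygen to the same face of C2=C3, which sets C2 and C3 syn to the hydroxyl. The electron-poor dienoate has no directing group and should not react.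

**Step 19**
Reactants: 24 ethyl (2E,4E)-5-[(1S,2S,3R,6S,7R,10S)-2,3-epoxy-1-hydroxy-3,10-dimethylbicyclo[5.3.0]dec-7-yl]hexa-2,4-dienoate
Product: 25 (1S,2S,3R,6S,7R,10S)-2,3-epoxy-7-[(2E,4E)-6-hydroxy-6-methylhepta-2,4-dien-2-yl]-3,10-dimethylbicyclo[5.3.0]decan-1-ol
Conditions: MeLi (5 equiv), THF, −78 → 0 °C; then H2O
Reagents that add atoms: methyllithium, [Li]C
Why: Double 1,2-addition of methyllithium to the ester gives the tertiary carbinol C15. The C1 hydroxyl is carried as its lithium alkoxide, and a trisubstituted epoxide is not opened at this temperature.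

**Step 20**
Reactants: 25 (1S,2S,3R,6S,7R,10S)-2,3-epoxy-7-[(2E,4E)-6-hydroxy-6-methylhepta-2,4-dien-2-yl]-3,10-dimethylbicyclo[5.3.0]decan-1-ol
Product: 26 (1S,2S,3R,6S,7R,10S)-2,3-epoxy-7-[(2E,4E)-6-hydroxy-6-methylhepta-2,4-dien-2-yl]-3,10-dimethylbicyclo[5.3.0]dec-1-yl acetate (CNP0265175.2)
Conditions: Ac2O, pyridine, DMAP (cat.), CH2Cl2, 0 °C → rt
Reagents that add atoms: acetic anhydride, CC(=O)OC(C)=O
Why: Acylation of the secondary alcohol in the presence of a tertiary one, which reacts far more slowly under these conditions. The medium is basic throughout, so neither the epoxide nor the doubly allylic carbinol is exposed to acid.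

## Compound list

1 | 3-acetyldihydrofuran-2(3H)-one (racemic) | CC(=O)C1CCOC1=O | starting material
2 | (3S)-3-[(1R)-1-hydroxyethyl]dihydrofuran-2(3H)-one | C[C@@H](O)[C@@H]1CCOC1=O | intermediate
3 | (3S)-3-[(1R)-1-(tert-butyldimethylsilyloxy)ethyl]dihydrofuran-2(3H)-one | C[C@@H](O[Si](C)(C)C(C)(C)C)[C@@H]1CCOC1=O | intermediate
4 | (3S)-3-[(1R)-1-(tert-butyldimethylsilyloxy)ethyl]tetrahydrofuran-2-ol (both anomers) | C[C@@H](O[Si](C)(C)C(C)(C)C)[C@@H]1CCOC1O | intermediate
5 | (3R)-3-[(1R)-1-(tert-butyldimethylsilyloxy)ethyl]pent-4-yn-1-ol | C[C@@H](O[Si](C)(C)C(C)(C)C)[C@@H](C#C)CCO | intermediate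
6 | (E)-alkenylzirconocene chloride from 5 (hydroxyl held as zirconium alkoxide in the flask) | C[C@@H](O[Si](C)(C)C(C)(C)C)[C@@H](/C=C/[Zr](Cl)(C1C=CC=C1)C1C=CC=C1)CCO | intermediate (not isolated)
7 | (3R,4E)-3-[(1R)-1-(tert-butyldimethylsilyloxy)ethyl]-5-iodopent-4-en-1-ol | C[C@@H](O[Si](C)(C)C(C)(C)C)[C@@H](/C=C/I)CCO | intermediate
8 | (E)-prop-1-en-1-ylboronic acid | C/C=C/B(O)O | starting material
9 | (3R,4E,6E)-3-[(1R)-1-(tert-butyldimethylsilyloxy)ethyl]octa-4,6-dien-1-ol | C[C@@H](O[Si](C)(C)C(C)(C)C)[C@@H](/C=C/C=C/C)CCO | intermediate
10 | (3R,4E,6E)-3-[(1R)-1-(tert-butyldimethylsilyloxy)ethyl]octa-4,6-dienal | C[C@@H](O[Si](C)(C)C(C)(C)C)[C@@H](/C=C/C=C/C)CC=O | intermediate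
11 | 3-(triphenylphosphoranylidene)butan-2-one | CC(=O)C(C)=P(c1ccccc1)(c1ccccc1)c1ccccc1 | starting material
12 | (3E,6R,7E,9E)-6-[(1R)-1-(tert-butyldimethylsilyloxy)ethyl]-3-methylundeca-3,7,9-trien-2-one | CC(=O)/C(C)=C/C[C@@H]([C@@H](C)O[Si](C)(C)C(C)(C)C)/C=C/C=C/C | intermediate
13 | (6R,7E,9E)-6-[(1R)-1-(tert-butyldimethylsilyloxy)ethyl]-2-[dimethyl(phenyl)silyloxy]-3-methylundeca-2,7,9-triene | CC(O[Si](C)(C)c1ccccc1)=C(C)CC[C@@H]([C@@H](C)O[Si](C)(C)C(C)(C)C)/C=C/C=C/C | intermediate
14 | (6R,7E,9E)-6-[(1R)-1-(tert-butyldimethylsilyloxy)ethyl]-3-chloro-3-methylundeca-7,9-dien-2-one (both C3 epimers) | CC(=O)C(C)(Cl)CC[C@@H]([C@@H](C)O[Si](C)(C)C(C)(C)C)/C=C/C=C/C | intermediate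
15 | oxyallyl cation (2-oxidoallyl cation) from 14 | C=C([O-])[C+](C)CC[C@@H]([C@@H](C)O[Si](C)(C)C(C)(C)C)/C=C/C=C/C | intermediate (not isolated)
16 | (3R,6S,7R,10S)-7-[(1R)-1-(tert-butyldimethylsilyloxy)ethyl]-3,10-dimethylbicyclo[5.3.0]dec-4-en-1-one (target numbering) | O=C1C[C@@H](C)C=C[C@H]2[C@H]([C@@H](C)O[Si](C)(C)C(C)(C)C)CC[C@]12C | intermediate
17 | (3S,6S,7R,10S)-7-[(1R)-1-(tert-butyldimethylsilyloxy)ethyl]-3,10-dimethylbicyclo[5.3.0]decan-1-one | O=C1C[C@@H](C)CC[C@H]2[C@H]([C@@H](C)O[Si](C)(C)C(C)(C)C)CC[C@]12C | intermediate
18 | (6S,7R,10S)-7-[(1R)-1-(tert-butyldimethylsilyloxy)ethyl]-3,10-dimethylbicyclo[5.3.0]dec-2-en-1-one | O=C1C=C(C)CC[C@H]2[C@H]([C@@H](C)O[Si](C)(C)C(C)(C)C)CC[C@]12C | intermediate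
19 | (6S,7R,10S)-7-[(1R)-1-hydroxyethyl]-3,10-dimethylbicyclo[5.3.0]dec-2-en-1-one | O=C1C=C(C)CC[C@H]2[C@H]([C@@H](C)O)CC[C@]12C | intermediate
20 | (6S,7R,10S)-7-acetyl-3,10-dimethylbicyclo[5.3.0]dec-2-en-1-one | O=C1C=C(C)CC[C@H]2[C@H](C(C)=O)CC[C@]12C | intermediate
21 | triethyl 4-phosphonocrotonate [ethyl (E)-4-(diethoxyphosphoryl)but-2-enoate] | CCOC(=O)/C=C/CP(=O)(OCC)OCC | starting material
22 | ethyl (2E,4E)-5-[(6S,7R,10S)-3,10-dimethyl-1-oxobicyclo[5.3.0]dec-2-en-7-yl]hexa-2,4-dienoate | O=C1C=C(C)CC[C@H]2[C@H](/C(C)=C/C=C/C(=O)OCC)CC[C@]12C | intermediate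
23 | ethyl (2E,4E)-5-[(1R,6S,7R,10S)-1-hydroxy-3,10-dimethylbicyclo[5.3.0]dec-2-en-7-yl]hexa-2,4-dienoate | O[C@@H]1C=C(C)CC[C@H]2[C@H](/C(C)=C/C=C/C(=O)OCC)CC[C@]12C | intermediate
24 | ethyl (2E,4E)-5-[(1S,2S,3R,6S,7R,10S)-2,3-epoxy-1-hydroxy-3,10-dimethylbicyclo[5.3.0]dec-7-yl]hexa-2,4-dienoate | O[C@@H]1[C@@H]2O[C@]2(C)CC[C@H]2[C@H](/C(C)=C/C=C/C(=O)OCC)CC[C@]12C | intermediate
25 | (1S,2S,3R,6S,7R,10S)-2,3-epoxy-7-[(2E,4E)-6-hydroxy-6-methylhepta-2,4-dien-2-yl]-3,10-dimethylbicyclo[5.3.0]decan-1-ol | O[C@@H]1[C@@H]2O[C@]2(C)CC[C@H]2[C@H](/C(C)=C/C=C/C(C)(C)O)CC[C@]12C | intermediate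
26 | (1S,2S,3R,6S,7R,10S)-2,3-epoxy-7-[(2E,4E)-6-hydroxy-6-methylhepta-2,4-dien-2-yl]-3,10-dimethylbicyclo[5.3.0]dec-1-yl acetate (CNP0265175.2) | CC(=O)O[C@@H]1[C@@H]2O[C@]2(C)CC[C@H]2[C@H](/C(C)=C/C=C/C(C)(C)O)CC[C@]12C | target

## Step count and least certain steps

Total step count: 20. Longest linear sequence: 20 steps, from 1 to 26; compounds 8, 11 and 21 are purchased.

**Step 11 (key step).** The most likely failure is insufficient discrimination between the extended and the compact approach of the diene, which would erode the trans fusion in favour of the cis-fused adduct. The cation may also be diverted by solvent capture or by loss of HCl to an enone. The fallback keeps the same two bonds but changes how the cation is made. It sets out from 14: soft enolization toward C2 (Et3SiOTf, Et3N, CH2Cl2, −78 °C) would give the 2-(triethylsilyloxy)allylic chloride F1. AgBF4 in CH2Cl2 at −78 °C would then ionize it to a 2-silyloxyallyl cation, a more electrophilic species that reacts at low temperature without a nucleophilic solvent. Its cycloadduct loses the silyl group on work-up and the sequence returns to the route at 16.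

**Step 17.** The hydride may be delivered mainly to the face opposite the C10 methyl, because the substrate bias overrides the catalyst or because the enone, not C10, behaves as the larger flank. The antipodal catalyst is the first check. The fallback accepts substrate control and corrects it afterwards. It sets out from 22: Luche reduction (NaBH4, CeCl3·7H2O, MeOH, −78 °C) should give the C1-epimeric allylic alcohol F2. Mitsunobu inversion (4-nitrobenzoic acid, PPh3, diisopropyl azodicarboxylate, toluene) would give the inverted 4-nitrobenzoate F3, and ethanolysis (K2CO3, EtOH) returns to the route at 23.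

**Step 16.** Geometric control at the new trisubstituted alkene C11=C12 may be incomplete, and the base may enolize either ketone. The fallback builds the chain in two stages, so that the trisubstituted alkene can be purified or equilibrated as an enal before the second, reliably (E)-selective olefination. It sets out from 20: Peterson olefination with lithiated N-tert-butyl-2-(trimethylsilyl)ethanimine followed by mild acid hydrolysis would give the (E)-enal F4. Horner–Wadsworth–Emmons reaction of F4 with triethyl phosphonoacetate (LiCl, DBU, MeCN) returns to the route at 22.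

**Step 4.** The lactol offers only a low concentration of the free aldehyde, so the homologation may be slow, and the basic medium may then epimerize C7 or eliminate the β-silyloxy group. The fallback avoids the lactol and the alkyne altogether. It sets out from 3: LiBH4 would give the diol F5, and pivaloyl chloride in pyridine at −20 °C should acylate the unhindered C9 hydroxyl to give the monopivalate F6. Dess–Martin oxidation would give the aldehyde F7, and Takai olefination (CrCl2, CHI3, THF) the (E)-vinyl iodide F8. Suzuki–Miyaura coupling of F8 with 8 would give the diene pivalate F9, and reductive removal of the pivalate (i-Bu2AlH, −78 °C) returns to the route at 9.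

**Step 13.** Dehydrogenation may run on past the enone to a dienone, or stop short, because seven-membered ketones are easily over-oxidized by IBX. The fallback separates enolization from oxidation. It sets out from 17: LiN(i-Pr)2 and Me3SiCl at −78 °C would give the trimethylsilyl enol ether F10, which can only form toward C2. Saegusa–Ito oxidation with Pd(OAc)2 in MeCN returns to the route at 18.

## Further compounds

F1 | step 11 | (6R,7E,9E)-6-[(1R)-1-(tert-butyldimethylsilyloxy)ethyl]-3-chloro-3-methyl-2-(triethylsilyloxy)undeca-1,7,9-triene (both C3 epimers) | C=C(O[Si](CC)(CC)CC)C(C)(Cl)CC[C@@H]([C@@H](C)O[Si](C)(C)C(C)(C)C)/C=C/C=C/C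
F2 | step 17 | ethyl (2E,4E)-5-[(1S,6S,7R,10S)-1-hydroxy-3,10-dimethylbicyclo[5.3.0]dec-2-en-7-yl]hexa-2,4-dienoate | O[C@H]1C=C(C)CC[C@H]2[C@H](/C(C)=C/C=C/C(=O)OCC)CC[C@]12C
F3 | step 17 | (1R,6S,7R,10S)-7-[(2E,4E)-6-ethoxy-6-oxohexa-2,4-dien-2-yl]-3,10-dimethylbicyclo[5.3.0]dec-2-en-1-yl 4-nitrobenzoate | O=C(O[C@@H]1C=C(C)CC[C@H]2[C@H](/C(C)=C/C=C/C(=O)OCC)CC[C@]12C)c1ccc(cc1)[N+](=O)[O-]
F4 | step 16 | (2E)-3-[(6S,7R,10S)-3,10-dimethyl-1-oxobicyclo[5.3.0]dec-2-en-7-yl]but-2-enal | O=C1C=C(C)CC[C@H]2[C@H](/C(C)=C/C=O)CC[C@]12C
F5 | step 4 | (2R)-2-[(1R)-1-(tert-butyldimethylsilyloxy)ethyl]butane-1,4-diol | C[C@@H](O[Si](C)(C)C(C)(C)C)[C@@H](CO)CCO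
F6 | step 4 | (3R,4R)-4-(tert-butyldimethylsilyloxy)-3-(hydroxymethyl)pentyl 2,2-dimethylpropanoate | C[C@@H](O[Si](C)(C)C(C)(C)C)[C@@H](CO)CCOC(=O)C(C)(C)C
F7 | step 4 | (3S,4R)-4-(tert-butyldimethylsilyloxy)-3-formylpentyl 2,2-dimethylpropanoate | C[C@@H](O[Si](C)(C)C(C)(C)C)[C@@H](C=O)CCOC(=O)C(C)(C)C
F8 | step 4 | (3R,4E)-3-[(1R)-1-(tert-butyldimethylsilyloxy)ethyl]-5-iodopent-4-en-1-yl 2,2-dimethylpropanoate | C[C@@H](O[Si](C)(C)C(C)(C)C)[C@@H](/C=C/I)CCOC(=O)C(C)(C)C
F9 | step 4 | (3R,4E,6E)-3-[(1R)-1-(tert-butyldimethylsilyloxy)ethyl]octa-4,6-dien-1-yl 2,2-dimethylpropanoate | C[C@@H](O[Si](C)(C)C(C)(C)C)[C@@H](/C=C/C=C/C)CCOC(=O)C(C)(C)C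
F10 | step 13 | (3S,6S,7R,10S)-7-[(1R)-1-(tert-butyldimethylsilyloxy)ethyl]-3,10-dimethyl-1-(trimethylsilyloxy)bicyclo[5.3.0]dec-1-ene (target numbering) | C[Si](C)(C)OC1=C[C@@H](C)CC[C@H]2[C@H]([C@@H](C)O[Si](C)(C)C(C)(C)C)CC[C@]12C
A1 | alternative 1 | C1 pinacol boronate of the 3,10-dimethyl-7-isopropenylbicyclo[5.3.0]deca-2,5-diene (target numbering) | CC1(C)OB(OC1(C)C)[C@@H]2C=C(C)CC=C3[C@H](C(C)=C)CC[C@]23C
A2 | alternative 1 | cis-divinylcyclopropane: 1-methyl-1-[(E)-2-(pinacolatoboryl)ethenyl]-2-[2-methyl-5-(prop-1-en-2-yl)cyclopent-1-en-1-yl]cyclopropane | CC1(C)OB(/C=C/[C@@]2(C)C[C@H]2C2=C(C)CC[C@H]2C(C)=C)OC1(C)C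
A3 | alternative 1 | (R)-limonene | CC1=CC[C@@H](CC1)C(C)=C
A4 | alternative 2 | methyl ester on C7 of the trans-fused 10-methylbicyclo[5.3.0]decane with ethylene ketal at C1 (target numbering) | COC(=O)[C@@H]1CC[C@@]2(C)[C@H]1CCCCC23OCCO3
A5 | alternative 2 | trans-fused 2-diazo ketone of the bicyclo[5.4.0]undecane (diazo on C7, ketone C11 between C7 and C8, ethylene ketal at C1) | [N-]=[N+]=C1C(=O)CC[C@@]2(C)[C@H]1CCCCC23OCCO3
A6 | alternative 3 | trans-7-allyl-3,7-dimethyl-6-[1-(2-methyl-1,3-dioxolan-2-yl)ethenyl]cyclohept-2-en-1-one | O=C1C=C(C)CC[C@@H](C(=C)C2(C)OCCO2)[C@]1(C)CC=C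
A7 | alternative 3 | 2,6-dimethylcyclohepta-2,6-dien-1-one | O=C1C=C(C)CCC=C1C
A8 | alternative 3 | diisobutyl[1-(2-methyl-1,3-dioxolan-2-yl)ethenyl]alane | C=C([Al](CC(C)C)CC(C)C)C1(C)OCCO1
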